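The numbers in the tables are calculated for substances that don't exist, noise included.

Whatever the ligand does, the complex is conserved: starting complex (M), complex with one exchanged (A) and complex with two exchanged (B), as fractions of the charge, add up to the whole. The gap in the readings is therefore B, and in beta it grows from 6.30 % at 5.00 h to 16.8 % at 15.0 h.

in all of them: starting complex 46 mM

| charge | incoming ligand | remark | time |
|---|---|---|---|
| delta | 0.62 equiv | run made earlier |  |
| zeta | 1.2 equiv | run made earlier |  |
| beta | 2.9 equiv | run made earlier |  |
| maple | 0.500 equiv |  | 2.0 d |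
| cedar | 1.50 equiv |  | 2.0 d |
| birch | 3.00 equiv |  | 2.0 d |

- delta (time / h: complex with one exchanged / %, starting complex / %): 2.00: 15.4, 84.7; 4.00: 22.8, 77.3; 6.00: 26.5, 73.3; 12.0: 32.3, 66.5; 25.0: 40.0, 57.7
- zeta (time / h: complex with one exchanged / %, starting complex / %): 2.00: 27.6, 72.1; 4.00: 40.2, 60.0; 6.00: 45.6, 53.9; 12.0: 54.0, 43.6; 25.0: 63.3, 32.3
- beta (time / h: complex with one exchanged / %, starting complex / %): 5.00: 73.2, 20.5; 10.0: 79.1, 8.8; 15.0: 78.7, 4.5; 20.0: 76.4, 3.0; 25.0: 73.1, 2.2

(standard deviation of a reading: 0.5 percentage points)

- amount of complex with one exchanged at the end, in percent of the starting complex charged, for each flask in turn (maple, cedar, birch)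

The forecast finds that “k falls with time, not conversion”, so we set the clock aside and count lifetimes of M instead, θ = ln(charge/M). If both exchanges are first order in the same free incoming ligand, its concentration cancels from the ratio s of their rate constants, and each lifetime of M adds s·A to B. Over that beta interval:

Δθ = 1.52, mean A = 76.0 %, ΔB = 10 percentage points

s = ΔB/(A·Δθ) = 0.0912

This reading s, the rate constant of the second exchange over that of the first, is the selectivity factor. Integrated with s held constant and both back reactions left out, it ties A to M with no time in it:

A = (M^s − M)/(1 − s)

In zeta at 25.0 h, M = 32.3 % gives 63.7 %, against a reading of 63.3 %.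

We commit to maple. If its whole ligand charge went onto the complex, M would stand near half the charge, giving A = 48.3 %. For the other end of a span we borrow delta's M at 25.0 h, 57.7 %, from a run with another charge and time, so this is an estimate and not a bound; it gives A = 41.2 %. The forecast gives 37 %, 75 % and 59 % for maple, cedar and birch, so its maple value lies lower than our span.

Maple, cedar and birch give 42.8 %, 76.1 % and 58.7 %.

    starting complex + incoming ligand ⇌ leaving ligand + complex with one exchanged (K = 2.40, k = 4.03 L mol⁻¹ h⁻¹)
    complex with one exchanged + incoming ligand ⇌ leaving ligand + complex with two exchanged (K = 2.05, k = 0.333 L mol⁻¹ h⁻¹)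
    leaving ligand → by-product carried off (k = 0.507 h⁻¹)
    leaving ligand + incoming ligand ⇌ idle adduct, settled at all times (K = 2100 L mol⁻¹)

Maple's 42.8 % lies inside our span and higher than the forecast's 37 %, with starting complex at 56.0 % at the end. Put into the rule, that M gives A = 42.7 %. In cedar, M = 13 % gives 77.0 %, and the flask holds 76.1 %.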